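Ring atoms are called C1 (ketone), C2 (methyl-bearing oxirane carbon), C3 (oxirane CH), C4 (CH2), C5 (side-chain carbon) and C6 (tigloyloxy carbon).
Retrosynthesis first clears the periphery: the O–OH group (singlet-oxygen ene on a prenyl ketone), the prenyl and allyl carbons, the exo-methylene carbon, the tiglate, the C6–O bond and the oxirane oxygen, leaving a 5-substituted 2-methylcyclohex-2-enone.
The enabling feature is that C2–C3 is the α,β-bond of the C1 ketone, with C1 and C3 in a 1,5-relationship through C6–C5–C4: without its oxygen bridge it is an aldol-condensation alkene, so the six-membered ring is cut at C2–C3 and at C5–C6 into tert-butyl 3-oxopentanoate and an enal.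
Forward: one flask joins C5–C6 (amine-catalysed Michael addition), closes the carbocycle at C2–C3 (aldol condensation) and expels the ester helper; the oxirane ring is then fused onto C2=C3, C6 is oxygenated and acylated, and the side chain is extended last.
Stereochemistry: C5 is set by the prolinol silyl ether catalyst and relays the rest: axial hydride gives a temporary C1 carbinol cis to the C5 arm, this hydroxyl directs the oxirane (C2, C3) to the same face, and the C6 oxygen enters anti to arm and oxirane.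

Key step: step 3

Remark: compounds 6, 7, 8, 20 and 22 are carried as mixtures at one centre that is destroyed later (the ester-bearing C6 or the side-chain carbinol); their SMILES leave that centre undefined.

Step 1
Reactants: 1 but-3-en-1-ol
Product: 2 tert-butyl(but-3-en-1-yloxy)diphenylsilane
Conditions: t-BuPh2SiCl, imidazole, DMF, 0 °C → rt
Reagents that add atoms: tert-butyl(chloro)diphenylsilane, CC(C)(C)[Si](Cl)(c1ccccc1)c1ccccc1
Why: Standard imidazole-promoted silylation of a primary alcohol; the tert-butyldiphenylsilyl ether is chosen because it should survive the hot acidic stage of step 3.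

Step 2
Reactants: 2 tert-butyl(but-3-en-1-yloxy)diphenylsilane; 3 (E)-but-2-enal (crotonaldehyde)
Product: 4 (2E)-5-[(tert-butyldiphenylsilyl)oxy]pent-2-enal
Conditions: second-generation Hoveyda–Grubbs catalyst (2 mol%), CH2Cl2, 40 °C
Reagents that add atoms: none
Why: Olefin cross-metathesis of a terminal alkene with crotonaldehyde is a well-precedented route to (E)-enals; the thermodynamically favoured E isomer should form while propene escapes.

Step 3
Reactants: 4 (2E)-5-[(tert-butyldiphenylsilyl)oxy]pent-2-enal; 5 tert-butyl 3-oxopentanoate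
Product: 9 (5S)-5-{2-[(tert-butyldiphenylsilyl)oxy]ethyl}-2-methylcyclohex-2-en-1-one, via Michael adduct 6 (not isolated), via cyclohexenone ester 7 (not isolated), via keto acid 8 (not isolated)
Conditions: (S)-2-{bis[3,5-bis(trifluoromethyl)phenyl][(trimethylsilyl)oxy]methyl}pyrrolidine (10 mol%), PhCO2H (10 mol%), toluene, rt; then TsOH·H2O (20 mol%), toluene, 80 °C
Reagents that add atoms: none
Why: The (S)-amine condenses with enal 4 to an (E)-iminium ion whose upper face is blocked by the diaryl(silyloxy)methyl group, so the enol of keto ester 5 adds 1,4 from the open face and sets C5 (adduct 6). Under TsOH the ethyl ketone enolises towards C2 and attacks the C3 aldehyde in a 6-(enolendo)-exo-trig aldol addition, dehydration gives the conjugated C2=C3 bond (7), and acidolysis of the tert-butyl ester followed by decarboxylation of β-keto acid 8 removes the activating group from C6. The closest known reaction type is the aminocatalytic Michael addition/aldol condensation of tert-butyl β-keto esters with enals to 5-substituted cyclohex-2-enones. The ring closure itself creates no stereocentre; the only new one, C5, is controlled by the catalyst, and the epimeric C6 centre of 6 and 7 converges because it becomes a methylene group. The step needs 1,4- over 1,2-addition (secured by iminium activation and the soft 1,3-dicarbonyl donor), closure through C2 rather than through the doubly activated C6 carbon (the latter would give a four-membered ring), and survival of the silyl ether in hot acid (the reason for choosing tert-butyldiphenylsilyl).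

Step 4
Reactants: 9 (5S)-5-{2-[(tert-butyldiphenylsilyl)oxy]ethyl}-2-methylcyclohex-2-en-1-one
Product: 10 (1R,5S)-5-{2-[(tert-butyldiphenylsilyl)oxy]ethyl}-2-methylcyclohex-2-en-1-ol
Conditions: NaBH4, CeCl3·7H2O, MeOH, −78 °C
Reagents that add atoms: none
Why: Luche 1,2-reduction; axial hydride delivery to the half-chair with the C5 arm equatorial should give the equatorial C1 alcohol cis to the arm, as in the reduction of carvone to cis-carveol.

Step 5
Reactants: 10 (1R,5S)-5-{2-[(tert-butyldiphenylsilyl)oxy]ethyl}-2-methylcyclohex-2-en-1-ol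
Product: 11 (1R,2R,4S,6S)-4-{2-[(tert-butyldiphenylsilyl)oxy]ethyl}-1-methyl-7-oxabicyclo[4.1.0]heptan-2-ol
Conditions: VO(acac)2 (5 mol%), t-BuOOH (decane), CH2Cl2, 0 °C → rt
Reagents that add atoms: tert-butyl hydroperoxide, CC(C)(C)OO
Why: Hydroxyl-directed vanadium-catalysed epoxidation of a cyclic allylic alcohol delivers oxygen to the face of the C1 hydroxyl, hence cis to the C5 arm, and sets C2 and C3 together.

Step 6
Reactants: 11 (1R,2R,4S,6S)-4-{2-[(tert-butyldiphenylsilyl)oxy]ethyl}-1-methyl-7-oxabicyclo[4.1.0]heptan-2-ol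
Product: 12 (1S,4R,6S)-4-{2-[(tert-butyldiphenylsilyl)oxy]ethyl}-1-methyl-7-oxabicyclo[4.1.0]heptan-2-one
Conditions: Dess–Martin periodinane, NaHCO3, CH2Cl2, 0 °C → rt
Reagents that add atoms: none
Why: Dess–Martin oxidation of the secondary alcohol removes the temporary C1 stereocentre and gives the α,β-epoxy ketone without touching the oxirane.

Step 7
Reactants: 12 (1S,4R,6S)-4-{2-[(tert-butyldiphenylsilyl)oxy]ethyl}-1-methyl-7-oxabicyclo[4.1.0]heptan-2-one
Product: 13 (1S,3S,4R,6S)-4-{2-[(tert-butyldiphenylsilyl)oxy]ethyl}-3-hydroxy-1-methyl-7-oxabicyclo[4.1.0]heptan-2-one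
Conditions: NaN(SiMe3)2, THF, −78 °C; then 3-phenyl-2-(phenylsulfonyl)oxaziridine, −78 °C; aq. NH4Cl
Reagents that add atoms: 3-phenyl-2-(phenylsulfonyl)oxaziridine, O=S(=O)(c1ccccc1)N1OC1c1ccccc1
Why: Enolate hydroxylation with a Davis oxaziridine; C2 is fully substituted, so only the C6 enolate can form, and the oxidant should approach anti to the adjacent C5 arm and to the oxirane oxygen, placing the C6 hydroxyl trans to both.

Step 8
Reactants: 13 (1S,3S,4R,6S)-4-{2-[(tert-butyldiphenylsilyl)oxy]ethyl}-3-hydroxy-1-methyl-7-oxabicyclo[4.1.0]heptan-2-one; 14 (2E)-2-methylbut-2-enoyl chloride (tigloyl chloride)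
Product: 15 (1S,3S,4R,6S)-4-{2-[(tert-butyldiphenylsilyl)oxy]ethyl}-1-methyl-2-oxo-7-oxabicyclo[4.1.0]heptan-3-yl (2E)-2-methylbut-2-enoate
Conditions: pyridine, 4-(dimethylamino)pyridine (cat.), CH2Cl2, 0 °C → rt
Reagents that add atoms: none
Why: Acylation of the secondary α-hydroxy ketone with an acid chloride under nucleophilic catalysis; the C6–O bond is not broken, so its configuration is kept, and the E geometry comes from the reagent.

Step 9
Reactants: 15 (1S,3S,4R,6S)-4-{2-[(tert-butyldiphenylsilyl)oxy]ethyl}-1-methyl-2-oxo-7-oxabicyclo[4.1.0]heptan-3-yl (2E)-2-methylbut-2-enoate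
Product: 16 (1S,3S,4R,6S)-4-(2-hydroxyethyl)-1-methyl-2-oxo-7-oxabicyclo[4.1.0]heptan-3-yl (2E)-2-methylbut-2-enoate
Conditions: Bu4NF, AcOH, THF, 0 °C → rt
Reagents that add atoms: none
Why: Fluoride cleavage of the silyl ether, buffered with acetic acid so that the base-sensitive α-acyloxy epoxy ketone is neither epimerised nor deacylated.

Step 10
Reactants: 16 (1S,3S,4R,6S)-4-(2-hydroxyethyl)-1-methyl-2-oxo-7-oxabicyclo[4.1.0]heptan-3-yl (2E)-2-methylbut-2-enoate
Product: 17 (1S,3S,4S,6S)-1-methyl-2-oxo-4-(2-oxoethyl)-7-oxabicyclo[4.1.0]heptan-3-yl (2E)-2-methylbut-2-enoate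
Conditions: Dess–Martin periodinane, NaHCO3, CH2Cl2, 0 °C
Reagents that add atoms: none
Why: Dess–Martin oxidation of the primary alcohol to the aldehyde under buffered, non-epimerising conditions.

Step 11
Reactants: 17 (1S,3S,4S,6S)-1-methyl-2-oxo-4-(2-oxoethyl)-7-oxabicyclo[4.1.0]heptan-3-yl (2E)-2-methylbut-2-enoate
Product: 18 (1S,3S,4S,6S)-1-methyl-2-oxo-4-(3-oxoprop-1-en-2-yl)-7-oxabicyclo[4.1.0]heptan-3-yl (2E)-2-methylbut-2-enoate
Conditions: 37% aq. HCHO, pyrrolidine (10 mol%), EtCO2H (10 mol%), i-PrOH, 45 °C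
Reagents that add atoms: formaldehyde, C=O
Why: Amine-catalysed Mannich condensation with formaldehyde followed by elimination (organocatalytic α-methylenation of aldehydes) installs the exo-methylene at the only enolisable aldehyde position; C5 is not α to a carbonyl and should keep its configuration.

Step 12
Reactants: 18 (1S,3S,4S,6S)-1-methyl-2-oxo-4-(3-oxoprop-1-en-2-yl)-7-oxabicyclo[4.1.0]heptan-3-yl (2E)-2-methylbut-2-enoate; 19 3-bromoprop-1-ene (allyl bromide)
Product: 20 (1S,3S,4S,6S)-4-(3-hydroxyhexa-1,5-dien-2-yl)-1-methyl-2-oxo-7-oxabicyclo[4.1.0]heptan-3-yl (2E)-2-methylbut-2-enoate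
Conditions: In powder, THF/H2O (1:1), rt
Reagents that add atoms: none
Why: Barbier-type indium-mediated allylation in aqueous THF should be selective for the aldehyde over the hindered ring ketone, the oxirane and the ester and adds 1,2 to the enal; the new carbinol centre forms as a mixture that is removed in step 14.

Step 13
Reactants: 20 (1S,3S,4S,6S)-4-(3-hydroxyhexa-1,5-dien-2-yl)-1-methyl-2-oxo-7-oxabicyclo[4.1.0]heptan-3-yl (2E)-2-methylbut-2-enoate; 21 2-methylbut-2-ene
Product: 22 (1S,3S,4S,6S)-4-(3-hydroxy-6-methylhepta-1,5-dien-2-yl)-1-methyl-2-oxo-7-oxabicyclo[4.1.0]heptan-3-yl (2E)-2-methylbut-2-enoate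
Conditions: second-generation Grubbs catalyst (5 mol%), 2-methylbut-2-ene (excess), CH2Cl2, 40 °C
Reagents that add atoms: none
Why: Cross-metathesis of a terminal alkene with 2-methylbut-2-ene is the standard conversion of allyl into prenyl; the 1,1-disubstituted alkene and the tiglate alkene are too hindered or electron-poor to take part.

Step 14
Reactants: 22 (1S,3S,4S,6S)-4-(3-hydroxy-6-methylhepta-1,5-dien-2-yl)-1-methyl-2-oxo-7-oxabicyclo[4.1.0]heptan-3-yl (2E)-2-methylbut-2-enoate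
Product: 23 (1S,3S,4S,6S)-1-methyl-4-(6-methyl-3-oxohepta-1,5-dien-2-yl)-2-oxo-7-oxabicyclo[4.1.0]heptan-3-yl (2E)-2-methylbut-2-enoate
Conditions: Dess–Martin periodinane, NaHCO3, CH2Cl2, 0 °C
Reagents that add atoms: none
Why: Dess–Martin oxidation of the allylic alcohol gives the α-methylene ketone under buffered conditions that should leave the β,γ-double bond out of conjugation.

Step 15
Reactants: 23 (1S,3S,4S,6S)-1-methyl-4-(6-methyl-3-oxohepta-1,5-dien-2-yl)-2-oxo-7-oxabicyclo[4.1.0]heptan-3-yl (2E)-2-methylbut-2-enoate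
Product: 24 (1S,3S,4S,6S)-4-[(4E)-6-hydroperoxy-6-methyl-3-oxohepta-1,4-dien-2-yl]-1-methyl-2-oxo-7-oxabicyclo[4.1.0]heptan-3-yl (2E)-2-methylbut-2-enoate
Conditions: O2, tetraphenylporphyrin (cat.), visible light, CH2Cl2, −20 °C
Reagents that add atoms: dioxygen, O=O
Why: Schenck ene reaction of singlet oxygen with the only electron-rich alkene; abstraction of the doubly activated α-keto allylic hydrogen, as in the photooxygenation of β,γ-unsaturated ketones to γ-hydroperoxy enones, should place the hydroperoxide on the tertiary carbon and the new double bond in (E)-conjugation.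

Compound list
1 | but-3-en-1-ol | C=CCCO | starting material
2 | tert-butyl(but-3-en-1-yloxy)diphenylsilane | C=CCCO[Si](c1ccccc1)(c1ccccc1)C(C)(C)C | intermediate
3 | (E)-but-2-enal (crotonaldehyde) | C/C=C/C=O | starting material
4 | (2E)-5-[(tert-butyldiphenylsilyl)oxy]pent-2-enal | O=C/C=C/CCO[Si](c1ccccc1)(c1ccccc1)C(C)(C)C | intermediate
5 | tert-butyl 3-oxopentanoate | CCC(=O)CC(=O)OC(C)(C)C | starting material
6 | tert-butyl (3R)-5-[(tert-butyldiphenylsilyl)oxy]-3-(2-oxoethyl)-2-propanoylpentanoate (both C2 epimers; Michael adduct) | CCC(=O)C(C(=O)OC(C)(C)C)[C@@H](CC=O)CCO[Si](c1ccccc1)(c1ccccc1)C(C)(C)C | intermediate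
7 | tert-butyl (6S)-6-{2-[(tert-butyldiphenylsilyl)oxy]ethyl}-3-methyl-2-oxocyclohex-3-ene-1-carboxylate (both C1 epimers) | CC(C)(C)[Si](c1ccccc1)(c1ccccc1)OCC[C@@H]1CC=C(C)C(=O)C1C(=O)OC(C)(C)C | intermediate
8 | (6S)-6-{2-[(tert-butyldiphenylsilyl)oxy]ethyl}-3-methyl-2-oxocyclohex-3-ene-1-carboxylic acid (both C1 epimers) | CC(C)(C)[Si](c1ccccc1)(c1ccccc1)OCC[C@@H]1CC=C(C)C(=O)C1C(=O)O | intermediate
9 | (5S)-5-{2-[(tert-butyldiphenylsilyl)oxy]ethyl}-2-methylcyclohex-2-en-1-one | CC(C)(C)[Si](c1ccccc1)(c1ccccc1)OCC[C@@H]1CC=C(C)C(=O)C1 | intermediate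
10 | (1R,5S)-5-{2-[(tert-butyldiphenylsilyl)oxy]ethyl}-2-methylcyclohex-2-en-1-ol (hydroxyl cis to the C5 arm) | CC(C)(C)[Si](c1ccccc1)(c1ccccc1)OCC[C@@H]1CC=C(C)[C@H](O)C1 | intermediate
11 | (1R,2R,4S,6S)-4-{2-[(tert-butyldiphenylsilyl)oxy]ethyl}-1-methyl-7-oxabicyclo[4.1.0]heptan-2-ol (oxirane, hydroxyl and arm all cis) | CC(C)(C)[Si](c1ccccc1)(c1ccccc1)OCC[C@@H]1C[C@@H]2O[C@]2(C)[C@H](O)C1 | intermediate
12 | (1S,4R,6S)-4-{2-[(tert-butyldiphenylsilyl)oxy]ethyl}-1-methyl-7-oxabicyclo[4.1.0]heptan-2-one (oxirane cis to the arm) | CC(C)(C)[Si](c1ccccc1)(c1ccccc1)OCC[C@@H]1C[C@@H]2O[C@]2(C)C(=O)C1 | intermediate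
13 | (1S,3S,4R,6S)-4-{2-[(tert-butyldiphenylsilyl)oxy]ethyl}-3-hydroxy-1-methyl-7-oxabicyclo[4.1.0]heptan-2-one (hydroxyl trans to arm and oxirane) | CC(C)(C)[Si](c1ccccc1)(c1ccccc1)OCC[C@@H]1C[C@@H]2O[C@]2(C)C(=O)[C@H]1O | intermediate
14 | (2E)-2-methylbut-2-enoyl chloride (tigloyl chloride) | C/C=C(\C)C(=O)Cl | starting material
15 | (1S,3S,4R,6S)-4-{2-[(tert-butyldiphenylsilyl)oxy]ethyl}-1-methyl-2-oxo-7-oxabicyclo[4.1.0]heptan-3-yl (2E)-2-methylbut-2-enoate | CC(C)(C)[Si](c1ccccc1)(c1ccccc1)OCC[C@@H]1C[C@@H]2O[C@]2(C)C(=O)[C@H]1OC(=O)/C(C)=C/C | intermediate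
16 | (1S,3S,4R,6S)-4-(2-hydroxyethyl)-1-methyl-2-oxo-7-oxabicyclo[4.1.0]heptan-3-yl (2E)-2-methylbut-2-enoate | OCC[C@@H]1C[C@@H]2O[C@]2(C)C(=O)[C@H]1OC(=O)/C(C)=C/C | intermediate
17 | (1S,3S,4S,6S)-1-methyl-2-oxo-4-(2-oxoethyl)-7-oxabicyclo[4.1.0]heptan-3-yl (2E)-2-methylbut-2-enoate | O=CC[C@@H]1C[C@@H]2O[C@]2(C)C(=O)[C@H]1OC(=O)/C(C)=C/C | intermediate
18 | (1S,3S,4S,6S)-1-methyl-2-oxo-4-(3-oxoprop-1-en-2-yl)-7-oxabicyclo[4.1.0]heptan-3-yl (2E)-2-methylbut-2-enoate | C=C(C=O)[C@@H]1C[C@@H]2O[C@]2(C)C(=O)[C@H]1OC(=O)/C(C)=C/C | intermediate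
19 | 3-bromoprop-1-ene (allyl bromide) | C=CCBr | starting material
20 | (1S,3S,4S,6S)-4-(3-hydroxyhexa-1,5-dien-2-yl)-1-methyl-2-oxo-7-oxabicyclo[4.1.0]heptan-3-yl (2E)-2-methylbut-2-enoate (both carbinol epimers) | C=C(C(O)CC=C)[C@@H]1C[C@@H]2O[C@]2(C)C(=O)[C@H]1OC(=O)/C(C)=C/C | intermediate
21 | 2-methylbut-2-ene | CC=C(C)C | starting material
22 | (1S,3S,4S,6S)-4-(3-hydroxy-6-methylhepta-1,5-dien-2-yl)-1-methyl-2-oxo-7-oxabicyclo[4.1.0]heptan-3-yl (2E)-2-methylbut-2-enoate (both carbinol epimers) | C=C(C(O)CC=C(C)C)[C@@H]1C[C@@H]2O[C@]2(C)C(=O)[C@H]1OC(=O)/C(C)=C/C | intermediate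
23 | (1S,3S,4S,6S)-1-methyl-4-(6-methyl-3-oxohepta-1,5-dien-2-yl)-2-oxo-7-oxabicyclo[4.1.0]heptan-3-yl (2E)-2-methylbut-2-enoate | C=C(C(=O)CC=C(C)C)[C@@H]1C[C@@H]2O[C@]2(C)C(=O)[C@H]1OC(=O)/C(C)=C/C | intermediate
24 | (1S,3S,4S,6S)-4-[(4E)-6-hydroperoxy-6-methyl-3-oxohepta-1,4-dien-2-yl]-1-methyl-2-oxo-7-oxabicyclo[4.1.0]heptan-3-yl (2E)-2-methylbut-2-enoate (CNP0284595.1) | C=C(C(=O)/C=C/C(C)(C)OO)[C@@H]1C[C@@H]2O[C@]2(C)C(=O)[C@H]1OC(=O)/C(C)=C/C | target

Total step count: 15. Longest linear sequence: 15 steps (steps 1 to 15).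

Steps most likely to fail

Step 15. Hydrogen abstraction may occur from the geminal methyl groups instead of the α-keto methylene (regioisomeric secondary hydroperoxide), or the β,γ-alkene of 23 may drift into conjugation before oxygenation. The fallback sets out from enal 18 and comes back at target 24; it brings the peroxide oxygen in together with its carbon atoms, so no regiochemical question arises. Nozaki–Hiyama–Kishi vinylation of 18 (vinyl bromide, CrCl2, cat. NiCl2, DMF) should give the divinyl carbinol (1S,3S,4S,6S)-4-(3-hydroxypenta-1,4-dien-2-yl)-1-methyl-2-oxo-7-oxabicyclo[4.1.0]heptan-3-yl (2E)-2-methylbut-2-enoate F1. Cross-metathesis of its monosubstituted alkene with 2-[(2-methoxypropan-2-yl)peroxy]-2-methylbut-3-ene (C=CC(C)(C)OOC(C)(C)OC, the peroxyketal of 2-methylbut-3-en-2-yl hydroperoxide; second-generation Hoveyda–Grubbs catalyst, CH2Cl2, 40 °C) should give the (E)-allylic alcohol (1S,3S,4S,6S)-4-{(4E)-3-hydroxy-6-[(2-methoxypropan-2-yl)peroxy]-6-methylhepta-1,4-dien-2-yl}-1-methyl-2-oxo-7-oxabicyclo[4.1.0]heptan-3-yl (2E)-2-methylbut-2-enoate F2. Dess–Martin oxidation gives the enone (1S,3S,4S,6S)-4-{(4E)-6-[(2-methoxypropan-2-yl)peroxy]-6-methyl-3-oxohepta-1,4-dien-2-yl}-1-methyl-2-oxo-7-oxabicyclo[4.1.0]heptan-3-yl (2E)-2-methylbut-2-enoate F3, and mild acid (AcOH, THF, H2O, rt) should free the hydroperoxide to give 24.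

Step 7. The C6 enolate of the epoxy ketone may attack its own oxirane framework (ring contraction of the Favorskii type), or the oxidant may not discriminate the two faces well enough. The fallback sets out from enone 9 and comes back at ester 15; it introduces the C6 oxygen before the oxirane exists. Kinetic deprotonation of 9 (KN(SiMe3)2, THF, −78 °C) and oxaziridine oxidation, anti to the C5 arm as is usual for 5-substituted cyclohexenones, should give (5S,6S)-5-{2-[(tert-butyldiphenylsilyl)oxy]ethyl}-6-hydroxy-2-methylcyclohex-2-en-1-one F4. Acylation with tigloyl chloride 14 (pyridine, cat. 4-(dimethylamino)pyridine) gives (1S,6S)-6-{2-[(tert-butyldiphenylsilyl)oxy]ethyl}-3-methyl-2-oxocyclohex-3-en-1-yl (2E)-2-methylbut-2-enoate F5. Reduction with NaBH4/CeCl3·7H2O (axial hydride, hydroxyl cis to the arm and trans to the ester) should give (1S,2S,6S)-6-{2-[(tert-butyldiphenylsilyl)oxy]ethyl}-2-hydroxy-3-methylcyclohex-3-en-1-yl (2E)-2-methylbut-2-enoate F6. Directed epoxidation (VO(acac)2, t-BuOOH) gives (1R,2R,3S,4R,6S)-4-{2-[(tert-butyldiphenylsilyl)oxy]ethyl}-2-hydroxy-1-methyl-7-oxabicyclo[4.1.0]heptan-3-yl (2E)-2-methylbut-2-enoate F7, and Dess–Martin oxidation returns 15.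

Step 3. Facial discrimination in the iminium addition to an unbranched aliphatic enal may be insufficient, or enantiomeric purity may erode during the hot acid stage. The fallback sets out from alcohol 10 of insufficient enantiomeric purity and comes back to 10; control of absolute configuration passes from the amine catalyst to an enzyme. Lipase-catalysed acylation (immobilised Candida antarctica lipase B, vinyl acetate, hexane, rt) should esterify the (1R)-alcohol preferentially, following the empirical rule for secondary alcohols, to give (1R,5S)-5-{2-[(tert-butyldiphenylsilyl)oxy]ethyl}-2-methylcyclohex-2-en-1-yl acetate F8. F8 is separated from the unreacted minor enantiomer and methanolysed (K2CO3, MeOH) back to 10.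

Further compounds
F1 | step 15 | (1S,3S,4S,6S)-4-(3-hydroxypenta-1,4-dien-2-yl)-1-methyl-2-oxo-7-oxabicyclo[4.1.0]heptan-3-yl (2E)-2-methylbut-2-enoate (both carbinol epimers) | C=C(C(O)C=C)[C@@H]1C[C@@H]2O[C@]2(C)C(=O)[C@H]1OC(=O)/C(C)=C/C
F2 | step 15 | (1S,3S,4S,6S)-4-{(4E)-3-hydroxy-6-[(2-methoxypropan-2-yl)peroxy]-6-methylhepta-1,4-dien-2-yl}-1-methyl-2-oxo-7-oxabicyclo[4.1.0]heptan-3-yl (2E)-2-methylbut-2-enoate (both carbinol epimers) | C=C(C(O)/C=C/C(C)(C)OOC(C)(C)OC)[C@@H]1C[C@@H]2O[C@]2(C)C(=O)[C@H]1OC(=O)/C(C)=C/C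
F3 | step 15 | (1S,3S,4S,6S)-4-{(4E)-6-[(2-methoxypropan-2-yl)peroxy]-6-methyl-3-oxohepta-1,4-dien-2-yl}-1-methyl-2-oxo-7-oxabicyclo[4.1.0]heptan-3-yl (2E)-2-methylbut-2-enoate | C=C(C(=O)/C=C/C(C)(C)OOC(C)(C)OC)[C@@H]1C[C@@H]2O[C@]2(C)C(=O)[C@H]1OC(=O)/C(C)=C/C
F4 | step 7 | (5S,6S)-5-{2-[(tert-butyldiphenylsilyl)oxy]ethyl}-6-hydroxy-2-methylcyclohex-2-en-1-one | CC(C)(C)[Si](c1ccccc1)(c1ccccc1)OCC[C@@H]1CC=C(C)C(=O)[C@H]1O
F5 | step 7 | (1S,6S)-6-{2-[(tert-butyldiphenylsilyl)oxy]ethyl}-3-methyl-2-oxocyclohex-3-en-1-yl (2E)-2-methylbut-2-enoate | CC(C)(C)[Si](c1ccccc1)(c1ccccc1)OCC[C@@H]1CC=C(C)C(=O)[C@H]1OC(=O)/C(C)=C/C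
F6 | step 7 | (1S,2S,6S)-6-{2-[(tert-butyldiphenylsilyl)oxy]ethyl}-2-hydroxy-3-methylcyclohex-3-en-1-yl (2E)-2-methylbut-2-enoate | CC(C)(C)[Si](c1ccccc1)(c1ccccc1)OCC[C@@H]1CC=C(C)[C@H](O)[C@H]1OC(=O)/C(C)=C/C
F7 | step 7 | (1R,2R,3S,4R,6S)-4-{2-[(tert-butyldiphenylsilyl)oxy]ethyl}-2-hydroxy-1-methyl-7-oxabicyclo[4.1.0]heptan-3-yl (2E)-2-methylbut-2-enoate | CC(C)(C)[Si](c1ccccc1)(c1ccccc1)OCC[C@@H]1C[C@@H]2O[C@]2(C)[C@H](O)[C@H]1OC(=O)/C(C)=C/C
F8 | step 3 | (1R,5S)-5-{2-[(tert-butyldiphenylsilyl)oxy]ethyl}-2-methylcyclohex-2-en-1-yl acetate | CC(C)(C)[Si](c1ccccc1)(c1ccccc1)OCC[C@@H]1CC=C(C)[C@H](OC(C)=O)C1
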